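**Retrosynthetic overview**

1. Target ⇐ Sharpless epoxidation of the (E)-allylic alcohol; the side chain comes from a methyl ketone (olefination, reduction) carried in as a ketal Grignard reagent.
2. Quaternary C9 ⇐ axial conjugate methylation of the C1-oxo C9=C10 enone, trapped as the C1 enol triflate and reduced to the C1=C10 alkene; that enone ⇐ oxidative 1,3-transposition of the tertiary allylic alcohol made from the bicyclic C9 ketone.
3. Ring B ⇐ 6-endo radical conjugate addition joining C6 to C7 (key step). The enabling feature is that C7 lies between the CH2 on C5 (C6) and the methyl-bearing C8, and C8 is one carbon from the ring-fusion alkene carbon C10. A 2-methylpropenoyl group on C10 (temporary C9 carbonyl) therefore puts its free CH2 terminus (C7) six atoms from a radical at C6, and the same carbonyl later sets C8 and becomes the quaternary C9.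
4. Ring A is bought. C4 is set by catalytic conjugate methylation, C5 by a temporary cis-fused γ-lactone (C18–O–C6), C8 by equilibration next to the C9 ketone, C9 by the ring B conformation, and C13/C14 by the tartrate.
5. Ring order: ring A (given) → temporary lactone ring (step 1, opened in step 4) → ring B (step 6) → oxirane (step 14).

Key step: step 6

Remark: halimane numbering is used in the text (ring A = C1–C5, C10; ring B = C5–C10; C18 = ester carbon on C4; C17, C20 = methyls on C8, C9; C11–C16 = side chain). The three starting materials are taken as purchasable, and in step 1 the ligand antipode is the one that gives the (S)-quaternary centre.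

**Route**

Step 1
Reactants: 1 methyl 3-oxocyclohex-1-ene-1-carboxylate
Product: 4 (3aR,7aS)-7a-methylhexahydro-2-benzofuran-1,4-dione, via methylzinc enolate 2 (not isolated), via hydroxymethyl keto ester 3 (not isolated)
Conditions: Me2Zn (3 equiv), (CuOTf)2·C6H6 (2.5 mol %), chiral bidentate N-heterocyclic carbene ligand (5 mol %), t-BuOMe, −30 °C; then monomeric CH2O in THF, −78 → 0 °C; aq. NH4Cl; then p-TsOH·H2O (10 mol %), CH2Cl2, 23 °C
Reagents that add atoms: dimethylzinc (C[Zn]C); formaldehyde (C=O)
Why: Copper-catalysed asymmetric conjugate addition of a dialkylzinc to the β-alkoxycarbonyl enone should set the C4 quaternary centre under catalyst control, the zinc enolate is hydroxymethylated regiospecifically at C5 (tandem conjugate addition–aldol), and acid-catalysed lactonization onto the neighbouring ester, strongly favoured for the cis isomer and fed by enolization of the C10 ketone, should fix C5 relative to C4 as the cis-fused γ-lactone.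

Step 2
Reactants: 4 (3aR,7aS)-7a-methylhexahydro-2-benzofuran-1,4-dione
Product: 6 (3aR,7aS)-7a-methyl-1-oxo-1,3,3a,6,7,7a-hexahydro-2-benzofuran-4-yl trifluoromethanesulfonate, via potassium enolate 5 (not isolated)
Conditions: KN(SiMe3)2 (1.05 equiv), THF, −78 °C; then PhNTf2, −78 → 0 °C
Reagents that add atoms: N-phenylbis(trifluoromethanesulfonimide) (O=S(=O)(N(c1ccccc1)S(=O)(=O)C(F)(F)F)C(F)(F)F)
Why: Kinetic deprotonation should occur at the unhindered C1 methylene and not at the ring-fusion C5–H, so O-triflation of the less substituted enolate (regioselective enol triflate formation) gives the C10 triflate with the C1=C10 double bond already in its final place and C5 no longer epimerizable.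

Step 3
Reactants: 6 (3aR,7aS)-7a-methyl-1-oxo-1,3,3a,6,7,7a-hexahydro-2-benzofuran-4-yl trifluoromethanesulfonate; 7 methacrolein
Product: 8 (3aR,7aS)-4-(1-hydroxy-2-methylprop-2-en-1-yl)-7a-methyl-3a,6,7,7a-tetrahydro-2-benzofuran-1(3H)-one (both carbinol epimers)
Conditions: CrCl2 (4 equiv), NiCl2 (2 mol %), DMF, 23 °C
Reagents that add atoms: none
Why: The Nozaki–Hiyama–Kishi coupling converts the enol triflate into an alkenylchromium species that adds 1,2 to the enal and tolerates the lactone, and the new carbinol centre (C9) may form as a mixture because it is oxidized in step 5.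

Step 4
Reactants: 8 (3aR,7aS)-4-(1-hydroxy-2-methylprop-2-en-1-yl)-7a-methyl-3a,6,7,7a-tetrahydro-2-benzofuran-1(3H)-one
Product: 10 methyl (1S,2R)-3-(1-hydroxy-2-methylprop-2-en-1-yl)-1-methyl-2-[(phenylselanyl)methyl]cyclohex-3-ene-1-carboxylate (both carbinol epimers), via sodium carboxylate 9 (not isolated)
Conditions: (PhSe)2 (0.75 equiv), NaH (1.6 equiv), THF, 65 °C; then 8, HMPA, 65 °C; then MeI (3 equiv), 23 °C
Reagents that add atoms: sodium benzeneselenolate ([Na+].[Se-]c1ccccc1), made in the flask from diphenyl diselenide (c1ccc(cc1)[Se][Se]c1ccccc1) and sodium hydride ([Na+].[H-]); iodomethane (CI)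
Why: SN2 alkyl–oxygen cleavage of the γ-lactone by the soft selenolate at the primary C6 (lactone opening by selenide anion), followed by O-methylation of the carboxylate, should turn the temporary ring into the C6 radical precursor and the C18 methyl ester without touching C5.

Step 5
Reactants: 10 methyl (1S,2R)-3-(1-hydroxy-2-methylprop-2-en-1-yl)-1-methyl-2-[(phenylselanyl)methyl]cyclohex-3-ene-1-carboxylate
Product: 11 methyl (1S,2R)-1-methyl-3-(2-methylprop-2-enoyl)-2-[(phenylselanyl)methyl]cyclohex-3-ene-1-carboxylate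
Conditions: activated MnO2 (20 equiv), CH2Cl2, 23 °C
Reagents that add atoms: none
Why: Activated MnO2 should oxidize the doubly allylic alcohol selectively to the cross-conjugated dienone (allylic alcohol oxidation) and leave the selenide untouched.

Step 6
Reactants: 11 methyl (1S,2R)-1-methyl-3-(2-methylprop-2-enoyl)-2-[(phenylselanyl)methyl]cyclohex-3-ene-1-carboxylate
Product: 13 methyl (1S,6R,8aR)-1,6-dimethyl-5-oxo-1,2,3,5,6,7,8,8a-octahydronaphthalene-1-carboxylate, via epimeric bicyclic enone 12 (not isolated)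
Conditions: Bu3SnH (1.3 equiv) and AIBN (0.2 equiv) added over 6 h to 11 in PhH (0.005 M), 80 °C; then DBU (0.2 equiv), CH2Cl2, 23 °C
Reagents that add atoms: none
Why: Bu3Sn• removes the phenylselanyl group from C6, the primary radical adds to C7, the free CH2 terminus of the 2-methylpropenoyl group on C10, and the tertiary α-keto radical at C8 takes hydrogen from Bu3SnH, which carries the chain. The closest known reaction type is the tin hydride-mediated Giese-type cyclization of alkyl radicals onto α-substituted vinyl ketones whose carbonyl lies inside the new ring. Ring B closes in the 6-endo-trig mode, since 5-exo attack would have to bond to the electron-poor, fully substituted C8 beside the carbonyl, against both polarity and sterics. C8 is the only new stereocentre; it is α to the temporary C9 ketone, and DBU should equilibrate it to the equatorial methyl, which on the ring B half-chair fixed by the axial H5 is the required (R) configuration, so C4 relays through C5 to C8. The step needs ring closure to outrun hydrogen transfer to the C6 radical and to ignore the second enone terminus C1; the activated acceptor with slow addition of Bu3SnH at high dilution secures the first, and the four-membered ring that attack at C1 would require secures the second. C5 stays fixed because it is not α to a carbonyl group, and the ester and the ring A alkene are inert to stannyl radicals under these conditions.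

Step 7
Reactants: 13 methyl (1S,6R,8aR)-1,6-dimethyl-5-oxo-1,2,3,5,6,7,8,8a-octahydronaphthalene-1-carboxylate; 14 2-(2-bromoethyl)-2-methyl-1,3-dioxolane
Product: 16 methyl (1S,6R,8aR)-5-hydroxy-1,6-dimethyl-5-[2-(2-methyl-1,3-dioxolan-2-yl)ethyl]-1,2,3,5,6,7,8,8a-octahydronaphthalene-1-carboxylate (both C5 carbinol epimers), via Grignard reagent 15 (not isolated)
Conditions: 14, Mg, THF, 30 °C; then 13, LaCl3·2LiCl (1.1 equiv), THF, −40 → 0 °C; aq. NH4Cl
Reagents that add atoms: none
Why: Lanthanum chloride-promoted 1,2-addition of the alkyl Grignard reagent to the hindered enone carbonyl should suppress enolization at C8 and conjugate addition and brings in C11–C13 and C16, the carbinol configuration being of no consequence because C9 becomes trigonal in step 8.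

Step 8
Reactants: 16 methyl (1S,6R,8aR)-5-hydroxy-1,6-dimethyl-5-[2-(2-methyl-1,3-dioxolan-2-yl)ethyl]-1,2,3,5,6,7,8,8a-octahydronaphthalene-1-carboxylate
Product: 17 methyl (1S,6R,8aR)-1,6-dimethyl-5-[2-(2-methyl-1,3-dioxolan-2-yl)ethyl]-4-oxo-1,2,3,4,6,7,8,8a-octahydronaphthalene-1-carboxylate
Conditions: pyridinium chlorochromate, C5H5NH[CrO3Cl] (3 equiv), NaOAc, 4 Å molecular sieves, CH2Cl2, 23 °C
Reagents that add atoms: pyridinium chlorochromate ([O-][Cr](=O)(=O)Cl.c1cc[nH+]cc1), source of the carbonyl oxygen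
Why: Oxidative 1,3-transposition of a tertiary allylic alcohol (Babler–Dauben oxidation) passes the chromate ester from C9 to C1 by a [3,3] shift and oxidizes it, which should give the enone with the C9=C10 bond held in ring B, C1 as carbonyl and no new stereocentre.

Step 9
Reactants: 17 methyl (1S,6R,8aR)-1,6-dimethyl-5-[2-(2-methyl-1,3-dioxolan-2-yl)ethyl]-4-oxo-1,2,3,4,6,7,8,8a-octahydronaphthalene-1-carboxylate
Product: 19 methyl (1S,5S,6R,8aR)-1,5,6-trimethyl-5-[2-(2-methyl-1,3-dioxolan-2-yl)ethyl]-4-[(trifluoromethanesulfonyl)oxy]-1,2,3,5,6,7,8,8a-octahydronaphthalene-1-carboxylate, via lithium enolate 18 (not isolated)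
Conditions: Me2CuLi (3 equiv, from CuI and MeLi), Et2O, −20 → 0 °C; then PhNTf2, THF, 0 → 23 °C
Reagents that add atoms: lithium dimethylcuprate ([Li+].C[Cu-]C), made in the flask from CuI ([Cu+].[I-]) and methyllithium ([Li]C); N-phenylbis(trifluoromethanesulfonimide) (O=S(=O)(N(c1ccccc1)S(=O)(=O)C(F)(F)F)C(F)(F)F)
Why: Conjugate addition of the cuprate to the s-cis alkylidene ketone (as with pulegone-type enones) should deliver methyl axially to C9 on the face of the axial H5, the chair-like trajectory for the ring B half-chair fixed by C5, so that C20 becomes cis to C17 and trans to the side chain, and the regiodefined enolate is trapped on oxygen as the C1 enol triflate (conjugate addition–enolate triflation).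

Step 10
Reactants: 19 methyl (1S,5S,6R,8aR)-1,5,6-trimethyl-5-[2-(2-methyl-1,3-dioxolan-2-yl)ethyl]-4-[(trifluoromethanesulfonyl)oxy]-1,2,3,5,6,7,8,8a-octahydronaphthalene-1-carboxylate
Product: 20 methyl (1S,5S,6R,8aR)-1,5,6-trimethyl-5-[2-(2-methyl-1,3-dioxolan-2-yl)ethyl]-1,2,3,5,6,7,8,8a-octahydronaphthalene-1-carboxylate
Conditions: Pd(OAc)2 (5 mol %), PPh3 (10 mol %), HCO2H (3 equiv), Bu3N (4 equiv), DMF, 60 °C
Reagents that add atoms: none
Why: Palladium-catalysed formate reduction of an enol triflate replaces the triflate by hydrogen without moving the double bond, which should give the C1=C10 alkene and leave ester and ketal untouched.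

Step 11
Reactants: 20 methyl (1S,5S,6R,8aR)-1,5,6-trimethyl-5-[2-(2-methyl-1,3-dioxolan-2-yl)ethyl]-1,2,3,5,6,7,8,8a-octahydronaphthalene-1-carboxylate
Product: 21 methyl (1S,5S,6R,8aR)-1,5,6-trimethyl-5-(3-oxobutyl)-1,2,3,5,6,7,8,8a-octahydronaphthalene-1-carboxylate
Conditions: pyridinium p-toluenesulfonate (0.2 equiv), acetone–H2O (10:1), 50 °C
Reagents that add atoms: water (O)
Why: Mild acid-catalysed hydrolysis of the dioxolane should free the methyl ketone while the trisubstituted alkene and the hindered ester are inert to this acid.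

Step 12
Reactants: 21 methyl (1S,5S,6R,8aR)-1,5,6-trimethyl-5-(3-oxobutyl)-1,2,3,5,6,7,8,8a-octahydronaphthalene-1-carboxylate
Product: 22 methyl (1S,5S,6R,8aR)-5-[(3E)-5-ethoxy-3-methyl-5-oxopent-3-en-1-yl]-1,5,6-trimethyl-1,2,3,5,6,7,8,8a-octahydronaphthalene-1-carboxylate
Conditions: (EtO)2P(O)CH2CO2Et (2 equiv), NaH (1.9 equiv), THF, 0 → 50 °C; chromatography
Reagents that add atoms: triethyl phosphonoacetate (CCOC(=O)CP(=O)(OCC)OCC)
Why: Horner–Wadsworth–Emmons olefination of the methyl ketone with the stabilized phosphonate should give mainly the (E)-trisubstituted enoate, the minor Z isomer being removed by chromatography.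

Step 13
Reactants: 22 methyl (1S,5S,6R,8aR)-5-[(3E)-5-ethoxy-3-methyl-5-oxopent-3-en-1-yl]-1,5,6-trimethyl-1,2,3,5,6,7,8,8a-octahydronaphthalene-1-carboxylate
Product: 23 methyl (1S,5S,6R,8aR)-5-[(3E)-5-hydroxy-3-methylpent-3-en-1-yl]-1,5,6-trimethyl-1,2,3,5,6,7,8,8a-octahydronaphthalene-1-carboxylate
Conditions: i-Bu2AlH (2.3 equiv), CH2Cl2, −78 °C; aqueous potassium sodium tartrate
Reagents that add atoms: none
Why: 1,2-Reduction of the unhindered conjugated ethyl ester by i-Bu2AlH at low temperature should outpace attack on the neopentyl-type methyl ester on C4 (chemoselective ester reduction) and give the (E)-allylic alcohol.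

Step 14
Reactants: 23 methyl (1S,5S,6R,8aR)-5-[(3E)-5-hydroxy-3-methylpent-3-en-1-yl]-1,5,6-trimethyl-1,2,3,5,6,7,8,8a-octahydronaphthalene-1-carboxylate
Product: 24 methyl (1S,5S,6R,8aR)-5-{2-[(2R,3R)-3-(hydroxymethyl)-2-methyloxiran-2-yl]ethyl}-1,5,6-trimethyl-1,2,3,5,6,7,8,8a-octahydronaphthalene-1-carboxylate
Conditions: Ti(OiPr)4 (10 mol %), diethyl D-(−)-tartrate (12 mol %), t-BuOOH (2 equiv), 4 Å molecular sieves, CH2Cl2, −20 °C
Reagents that add atoms: tert-butyl hydroperoxide (CC(C)(C)OO)
Why: In the Sharpless asymmetric epoxidation the titanium–tartrate complex transfers oxygen only to the allylic alcohol, and D-(−)-tartrate should give the (2R,3R)-epoxy alcohol from an (E)-3-methylalk-2-en-1-ol (the mirror image of the epoxygeraniol case), so C13 and C14 are set by reagent control and the C1=C10 alkene is untouched.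

**Compound list**

1 | methyl 3-oxocyclohex-1-ene-1-carboxylate | COC(=O)C1=CC(=O)CCC1 | starting material
2 | methyl (1S)-1-methyl-3-[(methylzincio)oxy]cyclohex-2-ene-1-carboxylate | COC(=O)[C@@]1(C)CCCC(O[Zn]C)=C1 | intermediate
3 | methyl (1S)-2-(hydroxymethyl)-1-methyl-3-oxocyclohexane-1-carboxylate (C2 epimers) | COC(=O)[C@@]1(C)CCCC(=O)C1CO | intermediate
4 | (3aR,7aS)-7a-methylhexahydro-2-benzofuran-1,4-dione | O=C1OC[C@@H]2C(=O)CCC[C@]12C | intermediate
5 | potassium (3aR,7aS)-7a-methyl-1-oxo-1,3,3a,6,7,7a-hexahydro-2-benzofuran-4-olate (enolate of 4) | O=C1OC[C@@H]2C(O[K])=CCC[C@]12C | intermediate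
6 | (3aR,7aS)-7a-methyl-1-oxo-1,3,3a,6,7,7a-hexahydro-2-benzofuran-4-yl trifluoromethanesulfonate | O=C1OC[C@@H]2C(OS(=O)(=O)C(F)(F)F)=CCC[C@]12C | intermediate
7 | methacrolein (2-methylprop-2-enal) | CC(=C)C=O | starting material
8 | (3aR,7aS)-4-(1-hydroxy-2-methylprop-2-en-1-yl)-7a-methyl-3a,6,7,7a-tetrahydro-2-benzofuran-1(3H)-one (carbinol epimers) | O=C1OC[C@@H]2C(C(O)C(C)=C)=CCC[C@]12C | intermediate
9 | sodium (1S,2R)-3-(1-hydroxy-2-methylprop-2-en-1-yl)-1-methyl-2-[(phenylselanyl)methyl]cyclohex-3-ene-1-carboxylate | [Na+].[O-]C(=O)[C@@]1(C)CCC=C(C(O)C(C)=C)[C@H]1C[Se]c1ccccc1 | intermediate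
10 | methyl (1S,2R)-3-(1-hydroxy-2-methylprop-2-en-1-yl)-1-methyl-2-[(phenylselanyl)methyl]cyclohex-3-ene-1-carboxylate (carbinol epimers) | COC(=O)[C@@]1(C)CCC=C(C(O)C(C)=C)[C@H]1C[Se]c1ccccc1 | intermediate
11 | methyl (1S,2R)-1-methyl-3-(2-methylprop-2-enoyl)-2-[(phenylselanyl)methyl]cyclohex-3-ene-1-carboxylate | COC(=O)[C@@]1(C)CCC=C(C(=O)C(C)=C)[C@H]1C[Se]c1ccccc1 | intermediate
12 | methyl (1S,8aR)-1,6-dimethyl-5-oxo-1,2,3,5,6,7,8,8a-octahydronaphthalene-1-carboxylate (C6 epimers) | COC(=O)[C@@]1(C)CCC=C2[C@H]1CCC(C)C2=O | intermediate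
13 | methyl (1S,6R,8aR)-1,6-dimethyl-5-oxo-1,2,3,5,6,7,8,8a-octahydronaphthalene-1-carboxylate | COC(=O)[C@@]1(C)CCC=C2[C@H]1CC[C@@H](C)C2=O | intermediate
14 | 2-(2-bromoethyl)-2-methyl-1,3-dioxolane | CC1(CCBr)OCCO1 | starting material
15 | [2-(2-methyl-1,3-dioxolan-2-yl)ethyl]magnesium bromide | CC1(CC[Mg]Br)OCCO1 | intermediate
16 | methyl (1S,6R,8aR)-5-hydroxy-1,6-dimethyl-5-[2-(2-methyl-1,3-dioxolan-2-yl)ethyl]-1,2,3,5,6,7,8,8a-octahydronaphthalene-1-carboxylate (C5 carbinol epimers) | COC(=O)[C@@]1(C)CCC=C2[C@H]1CC[C@@H](C)C2(O)CCC1(C)OCCO1 | intermediate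
17 | methyl (1S,6R,8aR)-1,6-dimethyl-5-[2-(2-methyl-1,3-dioxolan-2-yl)ethyl]-4-oxo-1,2,3,4,6,7,8,8a-octahydronaphthalene-1-carboxylate | COC(=O)[C@@]1(C)CCC(=O)C2=C(CCC3(C)OCCO3)[C@H](C)CC[C@@H]12 | intermediate
18 | lithium enolate formed from 17 by methyl addition at C5 of the naphthalene skeleton (C4–OLi, C4=C4a) | COC(=O)[C@@]1(C)CCC(O[Li])=C2[C@H]1CC[C@@H](C)[C@]2(C)CCC1(C)OCCO1 | intermediate
19 | methyl (1S,5S,6R,8aR)-1,5,6-trimethyl-5-[2-(2-methyl-1,3-dioxolan-2-yl)ethyl]-4-[(trifluoromethanesulfonyl)oxy]-1,2,3,5,6,7,8,8a-octahydronaphthalene-1-carboxylate | COC(=O)[C@@]1(C)CCC(OS(=O)(=O)C(F)(F)F)=C2[C@H]1CC[C@@H](C)[C@]2(C)CCC1(C)OCCO1 | intermediate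
20 | methyl (1S,5S,6R,8aR)-1,5,6-trimethyl-5-[2-(2-methyl-1,3-dioxolan-2-yl)ethyl]-1,2,3,5,6,7,8,8a-octahydronaphthalene-1-carboxylate | COC(=O)[C@@]1(C)CCC=C2[C@H]1CC[C@@H](C)[C@]2(C)CCC1(C)OCCO1 | intermediate
21 | methyl (1S,5S,6R,8aR)-1,5,6-trimethyl-5-(3-oxobutyl)-1,2,3,5,6,7,8,8a-octahydronaphthalene-1-carboxylate | COC(=O)[C@@]1(C)CCC=C2[C@H]1CC[C@@H](C)[C@]2(C)CCC(C)=O | intermediate
22 | methyl (1S,5S,6R,8aR)-5-[(3E)-5-ethoxy-3-methyl-5-oxopent-3-en-1-yl]-1,5,6-trimethyl-1,2,3,5,6,7,8,8a-octahydronaphthalene-1-carboxylate | COC(=O)[C@@]1(C)CCC=C2[C@H]1CC[C@@H](C)[C@]2(C)CC/C(C)=C/C(=O)OCC | intermediate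
23 | methyl (1S,5S,6R,8aR)-5-[(3E)-5-hydroxy-3-methylpent-3-en-1-yl]-1,5,6-trimethyl-1,2,3,5,6,7,8,8a-octahydronaphthalene-1-carboxylate | COC(=O)[C@@]1(C)CCC=C2[C@H]1CC[C@@H](C)[C@]2(C)CC/C(C)=C/CO | intermediate
24 | methyl (1S,5S,6R,8aR)-5-{2-[(2R,3R)-3-(hydroxymethyl)-2-methyloxiran-2-yl]ethyl}-1,5,6-trimethyl-1,2,3,5,6,7,8,8a-octahydronaphthalene-1-carboxylate | COC(=O)[C@@]1(C)CCC=C2[C@H]1CC[C@@H](C)[C@]2(C)CC[C@@]1(C)O[C@@H]1CO | target

**Count and risks**

Total step count: 14. Longest linear sequence: 14 steps (1 → 24).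

Steps most likely to fail:

Step 9. Conjugate addition to the tetrasubstituted, twisted enone may be sluggish, may turn into 1,2-addition or reduction, or may deliver methyl with poor facial selectivity. The fallback sets out from 17 and replaces the conjugate addition by an allylic substitution under reagent control. Oxazaborolidine-catalysed borane reduction (Corey–Bakshi–Shibata reduction) is run with the catalyst antipode that places the carbinol oxygen on the ring face opposite to H5. It should give methyl (1S,4R,6R,8aR)-4-hydroxy-1,6-dimethyl-5-[2-(2-methyl-1,3-dioxolan-2-yl)ethyl]-1,2,3,4,6,7,8,8a-octahydronaphthalene-1-carboxylate F1. Esterification with pyridine-2-carboxylic acid (DCC, DMAP) gives methyl (1S,4R,6R,8aR)-1,6-dimethyl-5-[2-(2-methyl-1,3-dioxolan-2-yl)ethyl]-4-[(pyridine-2-carbonyl)oxy]-1,2,3,4,6,7,8,8a-octahydronaphthalene-1-carboxylate F2. Anti-SN2′ substitution with MeMgBr and CuBr·SMe2 should place methyl on C9 on the face opposite to the leaving group, which is the H5 face, and move the double bond to C1=C10. The fallback returns to the route at 20.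

Step 6. Hydrogen transfer to the C6 radical before ring closure, tin hydride conjugate reduction, or oligomerization of the cross-conjugated dienone may erode the cyclization. The fallback sets out from 11 and reverses the order of carbonyl addition and ring closure. Addition of Grignard reagent 15 with LaCl3·2LiCl should give methyl (1S,2R)-3-[3-hydroxy-2-methyl-5-(2-methyl-1,3-dioxolan-2-yl)pent-1-en-3-yl]-1-methyl-2-[(phenylselanyl)methyl]cyclohex-3-ene-1-carboxylate F3. Tin hydride cyclization of the C6 radical onto the now non-conjugated 1,1-disubstituted alkene should be 6-endo because C8 is fully substituted and flanked by the quaternary carbinol carbon. The C8 radical should take hydrogen axially to leave the equatorial methyl, and any C8 epimer would be removed by chromatography. The fallback returns to the route at 16.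

Step 1. Capture of the zinc enolate by formaldehyde may be inefficient, and retro-aldol cleavage or dehydration to the α-methylene ketone may compete with lactonization and erode control at C5. The fallback sets out from 1 and separates the two bond formations. The same conjugate methylation is quenched with Me3SiOTf to isolate methyl (1S)-1-methyl-3-[(trimethylsilyl)oxy]cyclohex-2-ene-1-carboxylate F4. Lewis acid-catalysed hydroxymethylation in aqueous medium (Mukaiyama aldol reaction with aqueous CH2O and Yb(OTf)3 in THF) gives 3, and p-TsOH lactonization then returns to the route at 4.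

Further compounds
F1 | step 9 | methyl (1S,4R,6R,8aR)-4-hydroxy-1,6-dimethyl-5-[2-(2-methyl-1,3-dioxolan-2-yl)ethyl]-1,2,3,4,6,7,8,8a-octahydronaphthalene-1-carboxylate | COC(=O)[C@@]1(C)CC[C@@H](O)C2=C(CCC3(C)OCCO3)[C@H](C)CC[C@@H]12
F2 | step 9 | methyl (1S,4R,6R,8aR)-1,6-dimethyl-5-[2-(2-methyl-1,3-dioxolan-2-yl)ethyl]-4-[(pyridine-2-carbonyl)oxy]-1,2,3,4,6,7,8,8a-octahydronaphthalene-1-carboxylate | COC(=O)[C@@]1(C)CC[C@@H](OC(=O)c3ccccn3)C2=C(CCC3(C)OCCO3)[C@H](C)CC[C@@H]12
F3 | step 6 | methyl (1S,2R)-3-[3-hydroxy-2-methyl-5-(2-methyl-1,3-dioxolan-2-yl)pent-1-en-3-yl]-1-methyl-2-[(phenylselanyl)methyl]cyclohex-3-ene-1-carboxylate (carbinol epimers) | COC(=O)[C@@]1(C)CCC=C(C(O)(CCC2(C)OCCO2)C(C)=C)[C@H]1C[Se]c1ccccc1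
F4 | step 1 | methyl (1S)-1-methyl-3-[(trimethylsilyl)oxy]cyclohex-2-ene-1-carboxylate | COC(=O)[C@@]1(C)CCCC(O[Si](C)(C)C)=C1
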